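# Total synthesis plan for lancerodiol p-methoxybenzoate (25)

## The problem

- **Numbering.** Atoms follow the daucane numbering. C1 is the quaternary ring-fusion carbon bearing CH3. C2 and C3 are CH2. C4 is C(OH)(iPr). C5 is the ring-fusion CH. C6 is CH–O-anisoyl. C7=C8(CH3) is the alkene. C9 is C=O. C10 is CH2. β is the face of the C1 methyl group, so 25 is 1β-CH3, 4β-OH, 5α-H, 6α-O-acyl, that is (1R,4R,5S,6S).
- **Skeleton.** The target is a trans-fused bicyclo[5.3.0]decane. Neither a seven-membered ring nor a trans fusion next to a quaternary carbon forms readily by simple cyclisation.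
- **Stereocentres.** The four centres are contiguous. C5 is their hub, bonded to the quaternary C1, the fully substituted carbinol C4 and the carbinol C6.
- **Which centre controls which.** Only C4 can be made on its own. It must then control C1, which lies 1,3 to it across the cyclopentane. C5 can be adjusted only while C6 is a ketone. C6 can be set from the C4 hydroxyl, which lies 1,3 to it.
- **Sensitive groups.** C4–OH and C6–O form an aldol array, so retro-aldol and dehydration threaten once C6 is a ketone. The γ-acyloxy enone and the anisate do not survive cuprates, electron-transfer reagents, hydride or strong base. The ester therefore goes on last.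
- **Enabling feature.** In the seven-membered ring the five contiguous carbons C5–C6–C7–C8–C9 carry oxygen on C6 and C9. They are the carbon frame of a 3-oxidopyrylium, with C5 and C9 as termini and C6 as the oxido carbon. The other two ring atoms, C10 and C1, are then a 1,1-disubstituted alkene. The rest of the cyclopentane, C4–C3–C2, is exactly the three-atom tether from C5 to C1.
- **Consequence.** One intramolecular (5+2) cycloaddition can close both rings and set the quaternary carbon. The price is an oxygen bridge C5–O–C9 that must be opened again.

## Retrosynthesis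

**Ester C–O (25 ⇒ 23 + 24).** The acyl C–O bond of 25 is cut first, giving lancerodiol 23 and 4-methoxybenzoyl chloride 24. An earlier entry of the anisate would expose it to the cuprate, to SmI2 and to hydride. The precursor is eight carbons smaller. The forward reaction only has to tell the secondary allylic C6–OH from the tertiary C4–OH.

**C6–H (23 ⇒ 22).** The C6 carbinol is traced to the ene-dione 22.
- The C4 hydroxyl lies 1,3 to C6 on the β face. It can bind a borohydride and deliver hydride to C6 alone.
- C9 has no such handle, so the two carbonyl groups distinguish themselves without protecting groups.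
- With C6 as a ketone, C5 is still correctable.
- The forward step must be chemoselective (C6 over C9, 1,2 over 1,4) and give the 6α-alcohol.

**C7=C8, C9=O and C5–H (22 ⇒ 21 ⇒ 20 ⇒ 19 ⇒ 17).**
- 22 is the desilylated form of 21.
- 21 comes by oxidation, via diketone 20, from hydroxy ketone 19.
- In 19 the C5–H bond is exchanged for a bond from C5 to the C9 oxygen, which gives the bridged ketone 17.
- This bond is chosen because it is α to the C6 ketone, the one kind of C–O bond that SmI2 cleaves cleanly.
- Reconnection turns a flexible hydroazulene into a rigid 8-oxabicyclo[3.2.1]octanone, the retron of the (5+2) reaction.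
- The forward steps must put hydrogen on the α face of C5.

**C8–CH3 (17 ⇒ 16).** The C8 methyl is removed to give enone 16.
- This allows plain furan 8 as the four-carbon unit. A methyl-substituted furan would need regioselective metalation remote from the methyl group, which is not secured.
- It also saturates C7=C8 before the electron-transfer step, so only the α C5–O bond can leave. In an enone the vinylogous C9–O bond would compete.

**C1–C5 and C9–C10 (16 ⇒ 15 ⇒ 14), the key cut.** Both bonds are cut at once, giving the oxidopyrylium 15 and its precursor 14.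
- 16 has three rings, a quaternary carbon and four stereocentres. 14 has one ring and one defined stereocentre.
- No neighbouring pair of bonds removes both carbocycles together.
- The forward reaction must use the face of the dipole that places C1–CH3 syn to C4–O.

**Pyranone to furan (14 ⇒ 13 ⇒ 12).** No C–C bond is cut. The pyranone is the oxidised, ring-enlarged form of a furfuryl alcohol (Achmatowicz rearrangement). The furan supplies C6–C9 and the carbinol carbon becomes C5. The pendant alkene must survive the oxidant.

**C5–C6 (12 ⇒ 11 ⇒ 10 ⇒ 7 + 8).** The bond between the carbinol carbon and the furan is cut, giving the activated ester 7 and furan 8 (used as 9). Cutting C4–C5 instead would require an addition to an unsymmetrical dialkyl ketone, with no control at C4. The C4 hydroxyl must be masked (11). If left free it would trap C9 of the pyranone as a bicyclic ketal.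

**C3–C4 (7 ⇒ 3 + 5; 3 ⇒ 1 + 2; 5 ⇒ 4).** The side chain is removed from C4. What remains is the dioxolanone 3 of commercial hydroxy acid 1, which already holds C4, its oxygen, the isopropyl group and C5. Alkylation with iodide 5 (from alcohol 4) must replace H by carbon with retention.

## Roads not taken

**Alternative 1: ring-closing metathesis (the most obvious route).**
- *Cut:* C7=C8.
- *Forward key step:* ring-closing metathesis of dienone A1 with a Ru carbene catalyst.
- *Why the chosen plan is better:*
  - A1 already contains all four stereocentres, so the metathesis solves only the ring closure and sets nothing.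
  - The cyclopentane would come from enal A2 by conjugate addition at C1. There the carbon nucleophile (C10) must enter cis to the C4 isopropyl group, which is the hindered face.
  - The C6 carbinol would come from an unguided vinyl addition.
  - The closure itself must make a trisubstituted, electron-poor alkene in a seven-membered ring.
  - The hard part is moved into a long run-up. In the chosen plan the key step carries it.

**Alternative 2: the oxidopyrylium in the other orientation.**
- *Cut:* C5–C6 and C1–C10.
- *Forward key step:* intermolecular (5+2) cycloaddition of the ylide from acetoxypyranone A3 with cyclopentenol A4. This would give A5, with the oxygen bridge from C6 to C10.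
- *What speaks for it:* the oxidation pattern is ideal, with the C9 ketone, the C8 methyl and the C6 oxygen all in place.
- *Why it is rejected:*
  - Suprafacial addition to a cyclopentene can give only a cis ring fusion (H5 cis to C1–CH3), as in A5.
  - No carbonyl group next to C5 would allow correction.
  - An unactivated trisubstituted alkene is a poor partner for an untethered ylide, which would rather dimerise.
  - Approach anti to the isopropyl group gives the wrong relation of C1 to C4.
- The chosen orientation pays with a redox exchange between C6 and C9. In return it gains the tether, the trans relation and the control by C4.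

**Alternative 3: Rh-carbenoid formal (4+3).**
- *Cut:* C1–C10 and C7–C8.
- *Forward key step:* Rh-catalysed cyclopropanation/Cope rearrangement of vinylcyclopentene A7 with siloxyvinyl diazoacetate A8, giving A9. A7 would come from (S)-terpinen-4-ol A6 via A2.
- *What speaks for it:* C4 comes from the chiral pool, and the Cope step makes the quaternary C1.
- *Why it is rejected:*
  - A9 carries an ester where C8 needs a methyl group.
  - A9 has no oxygen at C6 and has C5 as an sp2 carbon.
  - The repair needs a hydroboration whose face is contested by the α-isopropyl group on one side and the β-methyl and β-oxygen on the other.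
  - It also needs several steps from ester to methyl, and a late dehydrogenation.
  - The β-hydroxy aldehyde on the way from A6 to A2 is prone to dehydration.
  - The chosen key step leaves oxygen on both C6 and C9.

Key step: step 9

Remark: the carbinol centre C5 in 12–14 and the acetal centre C9 in 13 and 14 form as mixtures. All are erased in ylide 15, so they are left undefined in the SMILES.

## Steps

Step 1
Reactants: 1 (R)-2-hydroxy-3-methylbutanoic acid; 2 pivalaldehyde
Product: 3 (2R,5R)-2-tert-butyl-5-isopropyl-1,3-dioxolan-4-one (cis)
Conditions: p-TsOH (cat.), H2SO4 (cat.), pentane, reflux, Dean–Stark; crystallisation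
Reagents that add atoms: none
Why: Acid-catalysed acetalisation with removal of water; the cis isomer is the favoured one and can be purified by crystallisation. The new acetal centre stores the chirality of 1 (self-regeneration of stereocentres).

Step 2
Reactants: 4 3-methylbut-3-en-1-ol
Product: 5 4-iodo-2-methylbut-1-ene
Conditions: I2, PPh3, imidazole, CH2Cl2, 0 °C to rt
Reagents that add atoms: iodine II
Why: Appel reaction of a primary alcohol; the 1,1-disubstituted alkene is inert under these conditions.

Step 3
Reactants: 3 (2R,5R)-2-tert-butyl-5-isopropyl-1,3-dioxolan-4-one; 5 4-iodo-2-methylbut-1-ene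
Product: 7 (2R,5R)-2-tert-butyl-5-isopropyl-5-(3-methylbut-3-en-1-yl)-1,3-dioxolan-4-one, via lithium enolate 6 (not isolated)
Conditions: LDA, THF, −78 °C; 5, DMPU, −78 to −30 °C
Reagents that add atoms: none
Why: Enolate alkylation under self-regeneration of stereocentres. The planar enolate 6 keeps only the acetal centre, whose tert-butyl group shields one face. The iodide therefore enters where H stood, which sets C4 as (R) with overall retention.

Step 4
Reactants: 7 (2R,5R)-2-tert-butyl-5-isopropyl-5-(3-methylbut-3-en-1-yl)-1,3-dioxolan-4-one; 8 furan
Product: 10 (R)-1-(furan-2-yl)-2-hydroxy-2-isopropyl-5-methylhex-5-en-1-one, via 2-furyllithium 9 (not isolated)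
Conditions: 8, n-BuLi, THF, −78 to 0 °C; then 7, −78 °C; aq. NH4Cl
Reagents that add atoms: none
Why: α-Lithiation of furan followed by acyl substitution at the activated lactone carbonyl forms C5–C6. The tetrahedral adduct should persist in the cold, which limits the reaction to one addition; on work-up it collapses with loss of pivalaldehyde. C4 is not touched.

Step 5
Reactants: 10 (R)-1-(furan-2-yl)-2-hydroxy-2-isopropyl-5-methylhex-5-en-1-one
Product: 11 (R)-1-(furan-2-yl)-2-isopropyl-5-methyl-2-(triethylsilyloxy)hex-5-en-1-one
Conditions: TESOTf, 2,6-lutidine, CH2Cl2, 0 °C to rt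
Reagents that add atoms: triethylsilyl trifluoromethanesulfonate CC[Si](CC)(CC)OS(=O)(=O)C(F)(F)F
Why: Silyl triflate silylation of a hindered tertiary alcohol; the ketone cannot enolise. The ether keeps the C4 oxygen from adding to C9 of the later pyranone and blocks retro-aldol and dehydration up to step 13.

Step 6
Reactants: 11 (R)-1-(furan-2-yl)-2-isopropyl-5-methyl-2-(triethylsilyloxy)hex-5-en-1-one
Product: 12 (2R)-1-(furan-2-yl)-2-isopropyl-5-methyl-2-(triethylsilyloxy)hex-5-en-1-ol (both C1 epimers)
Conditions: NaBH4, CeCl3·7H2O, MeOH, −20 to 0 °C
Reagents that add atoms: none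
Why: Luche reduction of a 2-acylfuran; the buffered, weakly basic medium should suppress 1,2-migration of the silyl group. The new carbinol centre (C5) is of no consequence because it is erased in step 9.

Step 7
Reactants: 12 (2R)-1-(furan-2-yl)-2-isopropyl-5-methyl-2-(triethylsilyloxy)hex-5-en-1-ol
Product: 13 6-hydroxy-2-[(3R)-2,6-dimethyl-3-(triethylsilyloxy)hept-6-en-3-yl]-2H-pyran-3(6H)-one
Conditions: VO(acac)2 (cat.), t-BuOOH, CH2Cl2, 0 °C to rt
Reagents that add atoms: tert-butyl hydroperoxide CC(C)(C)OO
Why: Achmatowicz rearrangement. The vanadium peroxide is bound by the furfuryl hydroxyl and oxidises the electron-rich furan, while the remote unactivated alkene is left alone.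

Step 8
Reactants: 13 6-hydroxy-2-[(3R)-2,6-dimethyl-3-(triethylsilyloxy)hept-6-en-3-yl]-2H-pyran-3(6H)-one
Product: 14 6-acetoxy-2-[(3R)-2,6-dimethyl-3-(triethylsilyloxy)hept-6-en-3-yl]-2H-pyran-3(6H)-one
Conditions: Ac2O, pyridine, DMAP (cat.), CH2Cl2, 0 °C
Reagents that add atoms: acetic anhydride CC(=O)OC(C)=O
Why: Acetylation of the only free hydroxyl, the hemiacetal OH, turns C9–O into a leaving group.

Step 9
Reactants: 14 6-acetoxy-2-[(3R)-2,6-dimethyl-3-(triethylsilyloxy)hept-6-en-3-yl]-2H-pyran-3(6H)-one
Product: 16 tricyclic enone 5α,9α-epoxy-4β-(triethylsilyloxy)-14-nordauc-7-en-6-one (O bridge anti to C1–CH3; C4–O syn to C1–CH3), via 3-oxidopyrylium ylide 15 (not isolated)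
Conditions: DBU, MeCN, high dilution, 60 °C
Reagents that add atoms: none
Why: DBU removes H5, which is α to both the ketone and the ring oxygen, and acetate leaves from C9, giving the 3-oxidopyrylium 15, a five-atom 4π dipole with termini C5 and C9. The dipole adds suprafacially to the tethered 1,1-disubstituted alkene in a thermally allowed [π4s+π2s] process; the closest known reaction is the intramolecular oxidopyrylium–alkene (5+2) cycloaddition with a three-atom tether, an established entry to hydroazulenes that also tolerates formation of a quaternary carbon. The C1–C5 bond closes the cyclopentane in the exo sense (C1 in the ring, C10 outside), and C1–C5 together with C9–C10 closes the seven-membered carbocycle, which remains bridged by the pyrylium oxygen as an 8-oxabicyclo[3.2.1]octenone. Regiochemistry is fixed by the tether, since C1 can reach only C5. C5 and C9 are set together because the planar dipole reacts on one face. C1 is set by geometry: the tether can span from C5 only to the exo position of C1, so the methyl group is endo and anti to the oxygen on C5, which is the trans relation of the target with O in the place of H5. The face of the dipole is chosen by C4: C3 must point towards the alkene, so one of the two other groups lies almost in the ring plane beside the oxido oxygen on C6, and the slim oxygen of the silyl ether should take that site rather than the branched isopropyl group (allylic 1,3-strain), which puts C4–O syn to C1–CH3. Dimerisation of 15 is opposed by high dilution and by the fully substituted C4 (Thorpe–Ingold effect).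

Step 10
Reactants: 16 tricyclic enone 5α,9α-epoxy-4β-(triethylsilyloxy)-14-nordauc-7-en-6-one
Product: 17 5α,9α-epoxy-4β-(triethylsilyloxy)daucan-6-one (C8–CH3 α and syn to the O bridge)
Conditions: Me2CuLi (CuI, MeLi), Et2O, −78 to −40 °C; aq. NH4Cl
Reagents that add atoms: lithium dimethylcuprate [Li+].C[Cu-]C
Why: Cuprate 1,4-addition to a β-monosubstituted enone brings in the C8 methyl. Attack should come from the face of the one-atom oxygen bridge, because the other face is covered by the C1–C10 bridge and its endo methyl. The C8 centre is erased in step 12.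

Step 11
Reactants: 17 5α,9α-epoxy-4β-(triethylsilyloxy)daucan-6-one
Product: 19 9α-hydroxy-4β-(triethylsilyloxy)-5αH-daucan-6-one, via samarium enolate 18 (not isolated)
Conditions: SmI2 (2.5 equiv), THF–MeOH, −78 °C
Reagents that add atoms: none
Why: SmI2 reduction of an α-alkoxy ketone: two electrons enter the C6 carbonyl, whose π system overlaps with the strained C5–O bond, and the oxygen leaves as the C9 alkoxide to give 18. C5 is set on protonation; the Sm(III)-bound C9 oxygen has just left C5 and stays over the α face, so it should relay the proton of its coordinated methanol to that face, with H taking the place of O. The trans-fused ketone is also expected to be the more stable epimer, since it holds C6 anti to the C4 isopropyl group.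

Step 12
Reactants: 19 9α-hydroxy-4β-(triethylsilyloxy)-5αH-daucan-6-one
Product: 21 4β-(triethylsilyloxy)-5αH-dauc-7-ene-6,9-dione, via saturated 1,4-diketone 20 (not isolated)
Conditions: IBX (4 equiv), DMSO, rt then 75 °C
Reagents that add atoms: none
Why: IBX oxidises the C9 alcohol to 20 and then dehydrogenates the ketone through its enol (IBX dehydrogenation). C7–C8 lies between both carbonyl groups and is the only ring position with hydrogen on both carbons, since C1 and C4 carry none.

Step 13
Reactants: 21 4β-(triethylsilyloxy)-5αH-dauc-7-ene-6,9-dione
Product: 22 4β-hydroxy-5αH-dauc-7-ene-6,9-dione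
Conditions: HF·pyridine, THF, 0 °C to rt
Reagents that add atoms: none
Why: Fluoride cleavage of the triethylsilyl ether in a weakly acidic medium avoids the basic conditions under which the β-hydroxy ketone could undergo retro-aldol cleavage.

Step 14
Reactants: 22 4β-hydroxy-5αH-dauc-7-ene-6,9-dione
Product: 23 lancerodiol (4β,6α-dihydroxy-5αH-dauc-7-en-9-one)
Conditions: Me4NBH(OAc)3, MeCN–AcOH, −30 °C
Reagents that add atoms: none
Why: Evans–Saksena reduction: the reagent reduces a ketone only after it has exchanged an acetate for a nearby hydroxyl, and from C4–O the hydride reaches C6 alone through a six-membered transition state, so C9 is left. Boron sits on the β face, so hydride enters C6 from β and the new hydroxyl is α (1,3-anti), which sets C6.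

Step 15
Reactants: 23 lancerodiol; 24 4-methoxybenzoyl chloride
Product: 25 lancerodiol p-methoxybenzoate, (3R,3aS,4S,8aR)-3-hydroxy-3-isopropyl-6,8a-dimethyl-7-oxo-1,2,3,3a,4,7,8,8a-octahydroazulen-4-yl 4-methoxybenzoate
Conditions: Et3N, DMAP, CH2Cl2, 0 °C to rt
Reagents that add atoms: none
Why: DMAP-catalysed acylation. The secondary C6–OH reacts, while the tertiary C4–OH, flanked by isopropyl and two ring carbons, does not. The mild amine base leaves the γ-acyloxy enone intact.

## Compound list

1 | (R)-2-hydroxy-3-methylbutanoic acid | CC(C)[C@@H](O)C(=O)O | starting material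
2 | pivalaldehyde | CC(C)(C)C=O | starting material
3 | (2R,5R)-2-tert-butyl-5-isopropyl-1,3-dioxolan-4-one | CC(C)[C@H]1O[C@@H](C(C)(C)C)OC1=O | intermediate
4 | 3-methylbut-3-en-1-ol | C=C(C)CCO | starting material
5 | 4-iodo-2-methylbut-1-ene | C=C(C)CCI | intermediate
6 | lithium enolate of 3 | CC(C)C1=C([O-])O[C@H](C(C)(C)C)O1.[Li+] | intermediate
7 | (2R,5R)-2-tert-butyl-5-isopropyl-5-(3-methylbut-3-en-1-yl)-1,3-dioxolan-4-one | CC(C)[C@@]1(CCC(C)=C)O[C@@H](C(C)(C)C)OC1=O | intermediate
8 | furan | c1ccoc1 | starting material
9 | 2-furyllithium | [Li]c1ccco1 | intermediate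
10 | (R)-1-(furan-2-yl)-2-hydroxy-2-isopropyl-5-methylhex-5-en-1-one | C=C(C)CC[C@@](O)(C(C)C)C(=O)c1ccco1 | intermediate
11 | (R)-1-(furan-2-yl)-2-isopropyl-5-methyl-2-(triethylsilyloxy)hex-5-en-1-one | C=C(C)CC[C@@](O[Si](CC)(CC)CC)(C(C)C)C(=O)c1ccco1 | intermediate
12 | (2R)-1-(furan-2-yl)-2-isopropyl-5-methyl-2-(triethylsilyloxy)hex-5-en-1-ol | C=C(C)CC[C@@](O[Si](CC)(CC)CC)(C(C)C)C(O)c1ccco1 | intermediate
13 | 6-hydroxy-2-[(3R)-2,6-dimethyl-3-(triethylsilyloxy)hept-6-en-3-yl]-2H-pyran-3(6H)-one | C=C(C)CC[C@@](O[Si](CC)(CC)CC)(C(C)C)C1OC(O)C=CC1=O | intermediate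
14 | 6-acetoxy-2-[(3R)-2,6-dimethyl-3-(triethylsilyloxy)hept-6-en-3-yl]-2H-pyran-3(6H)-one | C=C(C)CC[C@@](O[Si](CC)(CC)CC)(C(C)C)C1OC(OC(C)=O)C=CC1=O | intermediate
15 | 2-[(3R)-2,6-dimethyl-3-(triethylsilyloxy)hept-6-en-3-yl]pyrylium-3-olate | C=C(C)CC[C@@](O[Si](CC)(CC)CC)(C(C)C)c1[o+]cccc1[O-] | intermediate
16 | 5α,9α-epoxy-4β-(triethylsilyloxy)-14-nordauc-7-en-6-one | O=C2C=C[C@@H]4C[C@@]3(C)CC[C@@](O[Si](CC)(CC)CC)(C(C)C)[C@]23O4 | intermediate
17 | 5α,9α-epoxy-4β-(triethylsilyloxy)daucan-6-one (8α-CH3) | O=C2C[C@@H](C)[C@@H]4C[C@@]3(C)CC[C@@](O[Si](CC)(CC)CC)(C(C)C)[C@]23O4 | intermediate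
18 | bis(diiodosamarium) C5=C6 enolate / C9 alkoxide | I[Sm](I)OC1=C2[C@](O[Si](CC)(CC)CC)(C(C)C)CC[C@]2(C)C[C@H](O[Sm](I)I)[C@H](C)C1 | intermediate
19 | 9α-hydroxy-4β-(triethylsilyloxy)-5αH-daucan-6-one | O=C2C[C@@H](C)[C@@H](O)C[C@@]3(C)CC[C@@](O[Si](CC)(CC)CC)(C(C)C)[C@H]23 | intermediate
20 | 4β-(triethylsilyloxy)-5αH-daucane-6,9-dione | O=C2C[C@@H](C)C(=O)C[C@@]3(C)CC[C@@](O[Si](CC)(CC)CC)(C(C)C)[C@H]23 | intermediate
21 | 4β-(triethylsilyloxy)-5αH-dauc-7-ene-6,9-dione | O=C2C=C(C)C(=O)C[C@@]3(C)CC[C@@](O[Si](CC)(CC)CC)(C(C)C)[C@H]23 | intermediate
22 | 4β-hydroxy-5αH-dauc-7-ene-6,9-dione | O=C2C=C(C)C(=O)C[C@@]3(C)CC[C@@](O)(C(C)C)[C@H]23 | intermediate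
23 | lancerodiol | O[C@H]2C=C(C)C(=O)C[C@@]3(C)CC[C@@](O)(C(C)C)[C@H]23 | intermediate
24 | 4-methoxybenzoyl chloride | COc1ccc(C(=O)Cl)cc1 | starting material
25 | lancerodiol p-methoxybenzoate | COc1ccc(C(=O)O[C@H]2C=C(C)C(=O)C[C@@]3(C)CC[C@@](O)(C(C)C)[C@H]23)cc1 | target

## Step count and least certain steps

Total steps: 15. Longest linear sequence: 14 (steps 1 and 3–15, from 1).

**Step 9 (key step).**
- *Risk:* two things may go wrong. Facial discrimination by C4 may be insufficient, because neither the silyloxy nor the isopropyl group is small. The cycloaddition may also be slow, because C1–C5 joins two fully substituted carbons next to the fully substituted C4, which gives the ylide time to dimerise.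
- *Fallback:* control is moved from the substrate to a catalyst, and the reacting species is changed. The fallback sets out from 13. This is esterified with 4-(methylthio)benzoyl chloride to the pyranone 4-(methylthio)benzoate F1. F1 is treated with a chiral primary-amine thiourea and an achiral thiourea co-catalyst. Condensation at C6 and anion-binding ionisation give an aminopyrylium ion pair whose face is chosen by the catalyst. Hydrolysis of the iminium adduct brings the sequence back at 16.

**Step 11.**
- *Risk:* protonation of the enolate may occur from the β face, which carries only the methyl and oxygen substituents. That would give the cis ring fusion. Loss of the β-silyloxy group from the enolate is a lesser risk.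
- *Fallback:* C5 is left to thermodynamic instead of kinetic control. The fallback sets out from 19 as obtained, which is carried through step 12. The ene-dione is then equilibrated with DBU in toluene, where C5 is the only centre that can epimerise, and the sequence returns at 21. As a further filter, the directed reduction of step 14 can use only the isomer whose C6 is cis to the C4 hydroxyl. No new compound is made.

**Step 3.**
- *Risk:* substitution at the hindered, isopropyl-bearing enolate may be slow. E2 elimination of the homoallylic iodide, whose β-hydrogens are allylic, may compete.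
- *Fallback:* the SN2 reaction is replaced by a conjugate addition. The fallback sets out from 6, which is added to methyl vinyl ketone to give the keto dioxolanone F2, with the same anti-tert-butyl facial control. Wittig methylenation of the ketone with Ph3P=CH2 brings the sequence back at 7.

**Step 12.**
- *Risk:* dehydrogenation may be incomplete, or the silyl ether may be lost at the temperature the second oxidation needs.
- *Fallback:* the two oxidations are separated. The fallback sets out from 19, which is oxidised with Dess–Martin periodinane to 20, here isolated. Kinetic double enolisation (LDA, TMSCl) gives the bis(trimethylsilyl enol ether) F3 (C6=C7 and C9=C10). Saegusa–Ito oxidation with Pd(OAc)2 can eliminate only from C7 towards C8. The second enol ether is hydrolysed on work-up, which returns the sequence at 21.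

**Step 14.**
- *Risk:* hydride may add to the strongly electrophilic ene-dione C=C. Ligand exchange at the tertiary hydroxyl may also be slow enough to allow undirected reduction.
- *Fallback:* the directed reduction is carried out before the alkene exists. The fallback sets out from 19. Dess–Martin oxidation gives 20, and HF·pyridine gives the hydroxy diketone F4. Me4NBH(OAc)3 then gives 7,8-dihydrolancerodiol F5. Acylation with 24 gives the 7,8-dihydro anisate F6. A final IBX dehydrogenation of the C9 ketone can run only towards C8–C7, because C1 bears no hydrogen, and it returns the sequence at 25.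

## Further compounds

F1 | step 9 | 2-[(3R)-2,6-dimethyl-3-(triethylsilyloxy)hept-6-en-3-yl]-3-oxo-3,6-dihydro-2H-pyran-6-yl 4-(methylthio)benzoate | C=C(C)CC[C@@](O[Si](CC)(CC)CC)(C(C)C)C1OC(OC(=O)c2ccc(SC)cc2)C=CC1=O
F0 | step 11 | none | none
F2 | step 3 | (2R,5R)-2-tert-butyl-5-isopropyl-5-(3-oxobutyl)-1,3-dioxolan-4-one | CC(C)[C@@]1(CCC(C)=O)O[C@@H](C(C)(C)C)OC1=O
F3 | step 12 | 4β-(triethylsilyloxy)-6,9-bis(trimethylsilyloxy)-5αH-dauca-6,9-diene | C[Si](C)(C)OC2=C[C@@H](C)C(O[Si](C)(C)C)=C[C@@]3(C)CC[C@@](O[Si](CC)(CC)CC)(C(C)C)[C@H]23
F4 | step 14 | 4β-hydroxy-5αH-daucane-6,9-dione | O=C2C[C@@H](C)C(=O)C[C@@]3(C)CC[C@@](O)(C(C)C)[C@H]23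
F5 | step 14 | 7,8-dihydrolancerodiol (4β,6α-dihydroxy-5αH-daucan-9-one) | O[C@H]2C[C@@H](C)C(=O)C[C@@]3(C)CC[C@@](O)(C(C)C)[C@H]23
F6 | step 14 | 7,8-dihydrolancerodiol 6-O-(4-methoxybenzoate) | COc1ccc(C(=O)O[C@H]2C[C@@H](C)C(=O)C[C@@]3(C)CC[C@@](O)(C(C)C)[C@H]23)cc1
A1 | alternative 1 | metathesis precursor, 1-[(1R,2S,3R)-3-hydroxy-2-[(1S)-1-hydroxyprop-2-enyl]-3-isopropyl-1-methylcyclopentyl]-3-methylbut-3-en-2-one | C=C[C@H](O)[C@@H]1[C@@](C)(CC(=O)C(C)=C)CC[C@@]1(O)C(C)C
A2 | alternative 1 | (R)-5-hydroxy-5-isopropyl-2-methylcyclopent-1-ene-1-carbaldehyde | O=CC1=C(C)CC[C@@]1(O)C(C)C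
A3 | alternative 2 | 6-acetoxy-4-methyl-2H-pyran-3(6H)-one | CC1=CC(OC(C)=O)OCC1=O
A4 | alternative 2 | (R)-1-isopropyl-3-methylcyclopent-2-en-1-ol | CC1=C[C@](O)(C(C)C)CC1
A5 | alternative 2 | cis-fused 6,10-epoxy adduct (H5 cis to C1–CH3) | O=C1C(C)=C[C@H]2O[C@@H]1[C@]3(C)CC[C@@](O)(C(C)C)[C@H]23
A6 | alternative 3 | (S)-terpinen-4-ol | CC1=CC[C@](O)(C(C)C)CC1
A7 | alternative 3 | (R)-triethyl[(1-isopropyl-3-methyl-2-vinylcyclopent-2-en-1-yl)oxy]silane | C=CC1=C(C)CC[C@@]1(O[Si](CC)(CC)CC)C(C)C
A8 | alternative 3 | methyl 3-(tert-butyldimethylsilyloxy)-2-diazobut-3-enoate | COC(=O)C(=[N+]=[N-])C(=C)O[Si](C)(C)C(C)(C)C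
A9 | alternative 3 | formal (4+3) adduct, methyl 9-(tert-butyldimethylsilyloxy)-4β-(triethylsilyloxy)-14-nordauca-5,8-diene-8-carboxylate | COC(=O)C1=C(O[Si](C)(C)C(C)(C)C)C[C@@]2(C)CC[C@@](O[Si](CC)(CC)CC)(C(C)C)C2=CC1
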